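The route rests on disconnecting the C1–O1 and C7–O7 bonds, which turns the tertiary carbinol C1 and its CH2O arm into an exocyclic C1=C7 methylene on the six-membered ring C1–C6. One hydrogen-bond-directed dihydroxylation (OsO4, TMEDA) then forms both C–O bonds and sets the quaternary stereocentre C1. It exploits the free allylic C6 hydroxyl, which lies on the ring face opposite the cis C4/C5 diol and delivers O1 cis to O6. The precursor is a linearly conjugated semicyclic diene (C7=C1–C2=C3) with a C4/C5 acetonide and free C6–OH, built from the enzymatic cis-diol of bromobenzene, whose two stereocentres become C4 and C5.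

Key step: step 6

Remark: target numbering is used for all intermediates (C1 bears C7 and O1; C2=C3 is the ring alkene; C4, C5, C6 bear O4, O5, O6); the target is (1S,4R,5S,6S), with O4 and O5 on one ring face and O6 and O1 on the other.

Step 1
Reactants: 1 (1S,2S)-3-bromocyclohexa-3,5-diene-1,2-diol; 2 2,2-dimethoxypropane
Product: 3 (3aS,7aS)-4-bromo-2,2-dimethyl-3a,7a-dihydro-1,3-benzodioxole
Conditions: Me2C(OMe)2, p-TsOH (cat.), acetone, 0 °C to rt; then Et3N
Reagents that add atoms: 2,2-dimethoxypropane COC(C)(C)OC
Why: Acid-catalysed transketalisation (acetonide formation) of the cis-diol is faster than its dehydration to a phenol and touches neither stereocentre.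

Step 2
Reactants: 3
Product: 4 (3aS,4R,5R,7aS)-7-bromo-2,2-dimethyl-3a,4,5,7a-tetrahydro-1,3-benzodioxole-4,5-diol
Conditions: OsO4 (cat.), NMO, acetone/H2O, rt; aq. Na2SO3 quench
Reagents that add atoms: N-methylmorpholine N-oxide C[N+]1([O-])CCOCC1; water O; oxygen is passed on through catalytic osmium tetroxide O=[Os](=O)(=O)=O
Why: Catalytic OsO4/NMO syn-dihydroxylation should take the more electron-rich, bromine-free alkene from the face anti to the dioxolane ring, which sets the two new carbinol centres (future C1 and C6) trans to O5.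

Step 3
Reactants: 4
Product: 5 (3aS,4R,5R,7aR)-2,2-dimethyl-3a,4,5,7a-tetrahydro-1,3-benzodioxole-4,5-diol
Conditions: Bu3SnH, AIBN (cat.), toluene, 90 °C
Reagents that add atoms: none
Why: Radical-chain hydrodebromination of the vinyl bromide with the tin hydride exchanges Br for H at C3 and leaves all four stereocentres as they are (the descriptor at C7a changes only because a substituent priority changes).

Step 4
Reactants: 5
Product: 6 (3aS,4S,7aR)-4-hydroxy-2,2-dimethyl-3a,7a-dihydro-1,3-benzodioxol-5(4H)-one
Conditions: activated MnO2 (excess), CH2Cl2, rt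
Reagents that add atoms: none
Why: Allylic alcohol oxidation with MnO2 is chemoselective for the allylic carbinol (future C1), so the enone forms while the non-allylic C6 hydroxyl and its configuration stay untouched.

Step 5
Reactants: 6; 7 methyltriphenylphosphonium bromide
Product: 8 (3aS,4R,7aR)-2,2-dimethyl-5-methylidene-3a,4,5,7a-tetrahydro-1,3-benzodioxol-4-ol
Conditions: Ph3PCH3Br (3.5 equiv), KOtBu (3.3 equiv), THF, 0 °C; then 6, −78 to 0 °C
Reagents that add atoms: methyltriphenylphosphonium bromide C[P+](c1ccccc1)(c1ccccc1)c1ccccc1.[Br-]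
Why: Wittig methylenation with excess ylide acts on the C6 potassium alkoxide that forms first, whose negative charge disfavours enolisation and thus epimerisation at C6 or β-alkoxide loss from C5, so C7 is installed with the C6 centre unchanged.

Step 6
Reactants: 8
Product: 10 (3aS,4S,5S,7aR)-5-(hydroxymethyl)-2,2-dimethyl-3a,4,5,7a-tetrahydro-1,3-benzodioxole-4,5-diol, via osmate ester 9 (not isolated)
Conditions: OsO4 (1.05 equiv), TMEDA (1.1 equiv), CH2Cl2, −78 °C; then aq. Na2SO3, THF, reflux
Reagents that add atoms: osmium tetroxide O=[Os](=O)(=O)=O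
Why: The bidentate amine makes OsO4 a stronger hydrogen-bond acceptor, so the TMEDA-bound reagent docks on the free C6 hydroxyl and adds by [3+2] cycloaddition to the adjacent exocyclic C1=C7 bond from the O6 face, giving the chelated osmate ester 9 (hexavalent osmium) that sulfite cleaves reductively to the diol. The closest known reaction type is the hydrogen-bond-directed syn-dihydroxylation of cyclic allylic alcohols with stoichiometric OsO4 and TMEDA. No ring of the product is closed, the five-membered osmate chelate being transient. The one new stereocentre, C1, is controlled by the C6 carbinol through that hydrogen bond (O1 cis to O6, C7 on the other face), and the C4/C5 acetonide on the opposite face blocks the competing approach. The step needs site selectivity for C1=C7 over C2=C3 and reversal of the usual preference of undirected osmylation for the face anti to an allylic oxygen: the hydroxyl is allylic only to C1=C7, C2=C3 is hindered and inductively deactivated by the C4 acetonide oxygen, and one equivalent of reagent at −78 °C in a non-coordinating solvent keeps the hydrogen bond in control.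

Step 7
Reactants: 10; 11 benzoyl chloride
Product: 12 [(3aS,4S,5S,7aR)-4,5-dihydroxy-2,2-dimethyl-3a,4,5,7a-tetrahydro-1,3-benzodioxol-5-yl]methyl benzoate
Conditions: BzCl (1.05 equiv), pyridine, CH2Cl2, −20 °C
Reagents that add atoms: benzoyl chloride O=C(Cl)c1ccccc1
Why: Pyridine-mediated O-acylation (kinetic benzoylation) should select the primary O7 over the hindered secondary O6 and the tertiary O1 and creates no stereocentre.

Step 8
Reactants: 12
Product: 13 [(1S,4R,5R,6S)-1,4,5,6-tetrahydroxycyclohex-2-en-1-yl]methyl benzoate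
Conditions: AcOH/H2O (4:1), 50 °C
Reagents that add atoms: none
Why: Acid-catalysed acetal hydrolysis frees the cis C4/C5 diol with loss of acetone, and the benzoate and the inductively deactivated tertiary allylic carbinol should tolerate warm aqueous acetic acid (the C5 descriptor changes by priority only).

Step 9
Reactants: 13; 14 trimethyl orthobenzoate
Product: 16 [(1S,4R,5S,6S)-4-(benzoyloxy)-1,5,6-trihydroxycyclohex-2-en-1-yl]methyl benzoate, via cyclic orthobenzoate 15 (not isolated)
Conditions: PhC(OMe)3 (1.2 equiv), CSA (cat.), MeCN, rt; then AcOH/H2O (4:1), rt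
Reagents that add atoms: trimethyl orthobenzoate COC(OC)(OC)c1ccccc1; water O
Why: Orthoester exchange should engage the only bis-secondary cis-diol (C4/C5, the tertiary O1 being too slow to pair with O6 when the reagent is limited), and stereoelectronically controlled hydrolysis of the resulting 2-methoxy-2-phenyl-1,3-dioxolane opens to the ester on the pseudoaxial allylic O4 with the equatorial O5 set free, no stereocentre being affected.

Compound list
1 | (1S,2S)-3-bromocyclohexa-3,5-diene-1,2-diol | BrC1=CC=C[C@H](O)[C@@H]1O | starting material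
2 | 2,2-dimethoxypropane | COC(C)(C)OC | starting material
3 | (3aS,7aS)-4-bromo-2,2-dimethyl-3a,7a-dihydro-1,3-benzodioxole | BrC1=CC=C[C@H](OC2(C)C)[C@@H]1O2 | intermediate
4 | (3aS,4R,5R,7aS)-7-bromo-2,2-dimethyl-3a,4,5,7a-tetrahydro-1,3-benzodioxole-4,5-diol (diol anti to the acetonide) | O[C@@H]1C=C(Br)[C@@H](OC2(C)C)[C@@H](O2)[C@@H]1O | intermediate
5 | (3aS,4R,5R,7aR)-2,2-dimethyl-3a,4,5,7a-tetrahydro-1,3-benzodioxole-4,5-diol | O[C@@H]1C=C[C@@H](OC2(C)C)[C@@H](O2)[C@@H]1O | intermediate
6 | (3aS,4S,7aR)-4-hydroxy-2,2-dimethyl-3a,7a-dihydro-1,3-benzodioxol-5(4H)-one | O=C1C=C[C@@H](OC2(C)C)[C@@H](O2)[C@@H]1O | intermediate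
7 | methyltriphenylphosphonium bromide | C[P+](c1ccccc1)(c1ccccc1)c1ccccc1.[Br-] | starting material
8 | (3aS,4R,7aR)-2,2-dimethyl-5-methylidene-3a,4,5,7a-tetrahydro-1,3-benzodioxol-4-ol (key-step precursor) | C=C1C=C[C@@H](OC2(C)C)[C@@H](O2)[C@@H]1O | intermediate
9 | cyclic osmate ester of 8 across O1 and O7 (dioxo, hexavalent osmium, TMEDA-chelated; C1 configured as in 10; not isolated) | O4C[C@@]1(O[Os-2]45(=O)(=O)[N+](C)(C)CC[N+]5(C)C)C=C[C@@H](OC2(C)C)[C@@H](O2)[C@@H]1O | intermediate
10 | (3aS,4S,5S,7aR)-5-(hydroxymethyl)-2,2-dimethyl-3a,4,5,7a-tetrahydro-1,3-benzodioxole-4,5-diol (key-step product) | OC[C@@]1(O)C=C[C@@H](OC2(C)C)[C@@H](O2)[C@@H]1O | intermediate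
11 | benzoyl chloride | O=C(Cl)c1ccccc1 | starting material
12 | [(3aS,4S,5S,7aR)-4,5-dihydroxy-2,2-dimethyl-3a,4,5,7a-tetrahydro-1,3-benzodioxol-5-yl]methyl benzoate | O=C(OC[C@@]1(O)C=C[C@@H](OC2(C)C)[C@@H](O2)[C@@H]1O)c1ccccc1 | intermediate
13 | [(1S,4R,5R,6S)-1,4,5,6-tetrahydroxycyclohex-2-en-1-yl]methyl benzoate | O=C(OC[C@@]1(O)C=C[C@@H](O)[C@@H](O)[C@@H]1O)c1ccccc1 | intermediate
14 | trimethyl orthobenzoate | COC(OC)(OC)c1ccccc1 | starting material
15 | cyclic methyl orthobenzoate of 13 across O4 and O5 (2-methoxy-2-phenyl-1,3-dioxolane; both epimers at the orthoester carbon; ring stereocentres as in 13; not isolated) | O=C(OC[C@@]1(O)C=C[C@@H](OC2(OC)c3ccccc3)[C@@H](O2)[C@@H]1O)c1ccccc1 | intermediate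
16 | [(1S,4R,5S,6S)-4-(benzoyloxy)-1,5,6-trihydroxycyclohex-2-en-1-yl]methyl benzoate | O=C(OC[C@@]1(O)C=C[C@@H](OC(=O)c2ccccc2)[C@@H](O)[C@@H]1O)c1ccccc1 | target

Total step count: 9. Longest linear sequence: 9 steps (1 to 16).

Steps most likely to fail

Step 6. The hydrogen bond may fail to override the intrinsic preference of osmylation for the face anti to the allylic oxygen, or the ring alkene may be oxidised as well (poor facial or site selectivity). Fallback: from 8, hydroxyl-directed epoxidation with VO(acac)2 (cat.) and t-BuOOH in CH2Cl2 at 0 °C should deliver oxygen to C1=C7 syn to the C6 hydroxyl and give the C1/C7 spiro-epoxide F1. Opening of this 2,3-epoxy alcohol at the primary C7 with benzoic acid and Ti(OiPr)4 (CH2Cl2, rt) installs the O7 benzoate and frees O1 with the C1–O bond untouched, so the sequence comes back to the route at 12.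

Step 9. Orthoester exchange may also engage the cis O1/O6 pair, or the hemiorthoester may collapse without regiocontrol, so that the benzoyl group ends up on the wrong oxygen (loss of regioselectivity in the acyl transfer). Fallback: from 12, O6 is silylated (TBSOTf, 2,6-lutidine, CH2Cl2, −78 °C) to the O6 silyl ether F2, and the acetonide is hydrolysed (AcOH/H2O, 40 °C) to the C4/C5 diol F3. This only remaining vicinal diol is converted with PhC(OMe)3 and CSA into the cyclic orthobenzoate F4, which is opened in the same flask with aqueous AcOH to the O4 benzoate F5. HF·pyridine in THF then removes the silyl group without acyl migration, returning to the route at 16.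

Step 5. The basic ylide may enolise the γ,δ-dioxygenated enone, leading to β-alkoxide elimination and aromatisation or to epimerisation at C6 instead of olefination. Fallback: from 6, the hydroxyl is silylated (TBSCl, imidazole, DMF) to the silyl ether F6. The ketone is methylenated under non-basic conditions with the Petasis reagent Cp2TiMe2 (toluene, 65 °C) to the silyl-protected diene F7, and TBAF in THF frees O6, rejoining the route at 8.

Further compounds
F1 | step 6 | C1/C7 spiro-epoxide of 8, oxirane oxygen cis to the C6 hydroxyl | C3[C@@]1(O3)C=C[C@@H](OC2(C)C)[C@@H](O2)[C@@H]1O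
F2 | step 9 | O6 tert-butyldimethylsilyl ether of 12 | O=C(OC[C@@]1(O)C=C[C@@H](OC2(C)C)[C@@H](O2)[C@@H]1O[Si](C)(C)C(C)(C)C)c1ccccc1
F3 | step 9 | O6 tert-butyldimethylsilyl ether of 13 (O1, O4, O5 free) | O=C(OC[C@@]1(O)C=C[C@@H](O)[C@@H](O)[C@@H]1O[Si](C)(C)C(C)(C)C)c1ccccc1
F4 | step 9 | C4/C5 cyclic methyl orthobenzoate of F3 (both epimers at the orthoester carbon) | O=C(OC[C@@]1(O)C=C[C@@H](OC2(OC)c3ccccc3)[C@@H](O2)[C@@H]1O[Si](C)(C)C(C)(C)C)c1ccccc1
F5 | step 9 | O6 tert-butyldimethylsilyl ether of 16 | O=C(OC[C@@]1(O)C=C[C@@H](OC(=O)c2ccccc2)[C@@H](O)[C@@H]1O[Si](C)(C)C(C)(C)C)c1ccccc1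
F6 | step 5 | O6 tert-butyldimethylsilyl ether of 6 | O=C1C=C[C@@H](OC2(C)C)[C@@H](O2)[C@@H]1O[Si](C)(C)C(C)(C)C
F7 | step 5 | O6 tert-butyldimethylsilyl ether of 8 | C=C1C=C[C@@H](OC2(C)C)[C@@H](O2)[C@@H]1O[Si](C)(C)C(C)(C)C
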